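A direct plan would grow the chain linearly from the arene. An aryl Grignard reagent would open a three-carbon chiral epoxide to set C2, a masked C4–C6 aldehyde would be appended and C2–OH acetylated to give aldehyde A1. Aldol addition of heptan-2-one A2 and dehydration would give enone A3, a catalyst-controlled reduction would set C8 in allylic alcohol A4, and hydrogenation would finish. Its weakest points would be:
- the aldol addition and dehydration, two steps spent on a C6=C7 double bond and a C8 ketone that would be erased again;
- the enone reduction, where the reagent alone would have to tell n-pentyl from alkenyl, and a C8 epimer would be a hardly separable 1,7-diastereomer;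
- the acidic unmasking of the aldehyde beside the acetate, an acetal detour that would add length only.

The route rests on the C6–C7 bond inside the unfunctionalised C3–C7 pentamethylene tether, which offers no polar handle. It is made between two carbons of like polarity: the terminal olefin carbon of (R)-hexenyl acetate 6 and the primary radical released by decarboxylation of the redox-active ester 11. One nickel hydride catalysed anti-Markovnikov hydroalkylation would join the two stereodefined halves at the alkane oxidation level, each carrying its oxygen already differentiated (C2 acetate, C8 benzyl ether). C2 would come from a commercial epoxide and C8 from a Noyori hydrogenation, so the aldol–dehydration detour, the enone reduction and the acetal all disappear.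

Key step: step 8

Remark: locants C1–C13 are those of the tridecane chain of the target (C1 benzylic, C2 acetoxy, C8 hydroxy); (R)-2-(but-3-en-1-yl)oxirane and methyl 3-oxooctanoate are assumed to be purchasable.

Step 1
Reactants: 1 3-bromo-5-methoxyphenol
Product: 2 1-(benzyloxy)-3-bromo-5-methoxybenzene
Conditions: BnBr, K2CO3, DMF, rt
Reagents that add atoms: benzyl bromide, BrCc1ccccc1
Why: Williamson ether synthesis on the phenoxide should give an aryl benzyl ether that is inert to the Grignard, acylation and nickel hydride steps and falls in the final hydrogenolysis.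

Step 2
Reactants: 2 1-(benzyloxy)-3-bromo-5-methoxybenzene; 3 (R)-2-(but-3-en-1-yl)oxirane
Product: 5 (R)-1-[3-(benzyloxy)-5-methoxyphenyl]hex-5-en-2-ol, via aryl Grignard reagent 4 (not isolated)
Conditions: Mg, THF, 50 °C; then CuI (10 mol%), 3, −40 → −10 °C; sat. aq. NH4Cl
Reagents that add atoms: none
Why: Copper-catalysed SN2 opening of the terminal epoxide by the aryl Grignard reagent should occur at the unsubstituted carbon and form the C1–aryl bond, while the C2 stereocentre is bought with 3 and no bond to it is touched (R retained), the remote olefin being inert.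

Step 3
Reactants: 5 (R)-1-[3-(benzyloxy)-5-methoxyphenyl]hex-5-en-2-ol
Product: 6 (R)-1-[3-(benzyloxy)-5-methoxyphenyl]hex-5-en-2-yl acetate
Conditions: Ac2O, DMAP (5 mol%), pyridine, CH2Cl2, rt
Reagents that add atoms: acetic anhydride, CC(=O)OC(C)=O
Why: DMAP-catalysed O-acylation should install the acetate of the target with retention at C2 while this is the only hydroxyl present, so that C2–O and C8–O never have to be told apart.

Step 4
Reactants: 7 methyl 3-oxooctanoate
Product: 8 methyl (S)-3-hydroxyoctanoate
Conditions: H2 (50 atm), RuCl2[(S)-BINAP] (0.1 mol%), MeOH, 50 °C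
Reagents that add atoms: none
Why: Noyori asymmetric hydrogenation of the β-keto ester should proceed through the ester-chelated ruthenium hydride, in which the (S)-BINAP ligand directs hydride to one carbonyl face and sets the (S)-carbinol that becomes C8.

Step 5
Reactants: 8 methyl (S)-3-hydroxyoctanoate
Product: 9 methyl (S)-3-(benzyloxy)octanoate
Conditions: BnOC(=NH)CCl3 (1.5 equiv), TfOH (5 mol%), cyclohexane–CH2Cl2 (2:1), 0 °C → rt
Reagents that add atoms: benzyl 2,2,2-trichloroacetimidate, N=C(OCc1ccccc1)C(Cl)(Cl)Cl
Why: Acid-catalysed benzyl transfer from the trichloroacetimidate should etherify the β-hydroxyl without base, so that retro-aldol cleavage and elimination are avoided, the C–O bond of the stereocentre is not broken, and the ether later leaves together with the aryl benzyl ether.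

Step 6
Reactants: 9 methyl (S)-3-(benzyloxy)octanoate
Product: 10 (S)-3-(benzyloxy)octanoic acid
Conditions: LiOH·H2O, THF–MeOH–H2O, 0 °C → rt; then 1 M HCl
Reagents that add atoms: lithium hydroxide, [Li+].[OH-]
Why: Saponification by acyl–oxygen cleavage should leave the ether and the stereocentre untouched, the low temperature keeping β-elimination of benzyl oxide negligible.

Step 7
Reactants: 10 (S)-3-(benzyloxy)octanoic acid
Product: 11 1,3-dioxoisoindolin-2-yl (S)-3-(benzyloxy)octanoate
Conditions: N-hydroxyphthalimide (1.1 equiv), DIC (1.1 equiv), CH2Cl2, 0 °C → rt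
Reagents that add atoms: N-hydroxyphthalimide, O=C1c2ccccc2C(=O)N1O
Why: Carbodiimide-mediated (Steglich-type) esterification should give the redox-active ester, whose N–O bond accepts one electron under mild conditions and releases the primary C7 radical after loss of CO2.

Step 8
Reactants: 6 (R)-1-[3-(benzyloxy)-5-methoxyphenyl]hex-5-en-2-yl acetate; 11 1,3-dioxoisoindolin-2-yl (S)-3-(benzyloxy)octanoate
Product: 12 (2R,8S)-8-(benzyloxy)-1-[3-(benzyloxy)-5-methoxyphenyl]tridecan-2-yl acetate
Conditions: NiBr2·diglyme (10 mol%), 4,4′-di-tert-butyl-2,2′-bipyridine (12 mol%), (EtO)2MeSiH (2.5 equiv), 11 (1.5 equiv), DMAc, rt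
Reagents that add atoms: none
Why: A bipyridine nickel hydride formed from the precatalyst and the silane should insert the terminal C5=C6 olefin of 6 in the anti-Markovnikov sense to give a primary C6-alkylnickel species, while single-electron reduction of 11 by low-valent nickel cleaves the N–O bond, CO2 is lost, and the primary C7 radical is captured to give a dialkyl trivalent nickel complex whose reductive elimination forms the C6–C7 bond. The closest known reaction type is the nickel hydride catalysed decarboxylative hydroalkylation of unactivated terminal olefins with N-(acyloxy)phthalimides, a C(sp3)–C(sp3) coupling related to reductive olefin hydroalkylation with alkyl iodides. No ring is closed and no stereocentre is formed: C2 lies four bonds from the reacting olefin and C8 is β to the radical carbon, so both are carried through unchanged. The step needs linear regioselectivity, which the unhindered monosubstituted olefin and a bipyridine ligand without ortho substituents (poor at chain walking) should secure, and cross-selectivity, which is built in because the olefin enters only as the organonickel partner and the ester only as the radical. The β-benzyloxy group is a poor leaving group from a carbon radical, and the acetate, both benzyl ethers and the electron-rich arene should be inert to silane and low-valent nickel at room temperature.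

Step 9
Reactants: 12 (2R,8S)-8-(benzyloxy)-1-[3-(benzyloxy)-5-methoxyphenyl]tridecan-2-yl acetate
Product: 13 (2R,8S)-8-hydroxy-1-(3-hydroxy-5-methoxyphenyl)tridecan-2-yl acetate
Conditions: H2 (1 atm), 10% Pd/C, EtOAc–EtOH, rt
Reagents that add atoms: none
Why: Heterogeneous hydrogenolysis should cleave the aryl benzyl ether and the secondary alkyl benzyl ether in one operation, while the non-benzylic C2 acetate, the methyl ether and both stereocentres are not affected.

**Compound list**
1 | 3-bromo-5-methoxyphenol | COc1cc(O)cc(Br)c1 | starting material
2 | 1-(benzyloxy)-3-bromo-5-methoxybenzene | COc1cc(Br)cc(OCc2ccccc2)c1 | intermediate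
3 | (R)-2-(but-3-en-1-yl)oxirane [(R)-1,2-epoxy-5-hexene] | C=CCC[C@@H]1CO1 | starting material
4 | [3-(benzyloxy)-5-methoxyphenyl]magnesium bromide | COc1cc([Mg]Br)cc(OCc2ccccc2)c1 | intermediate
5 | (R)-1-[3-(benzyloxy)-5-methoxyphenyl]hex-5-en-2-ol | C=CCC[C@H](Cc1cc(OC)cc(OCc2ccccc2)c1)O | intermediate
6 | (R)-1-[3-(benzyloxy)-5-methoxyphenyl]hex-5-en-2-yl acetate | C=CCC[C@H](Cc1cc(OC)cc(OCc2ccccc2)c1)OC(C)=O | intermediate
7 | methyl 3-oxooctanoate | CCCCCC(=O)CC(=O)OC | starting material
8 | methyl (S)-3-hydroxyoctanoate | CCCCC[C@H](O)CC(=O)OC | intermediate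
9 | methyl (S)-3-(benzyloxy)octanoate | CCCCC[C@H](OCc1ccccc1)CC(=O)OC | intermediate
10 | (S)-3-(benzyloxy)octanoic acid | CCCCC[C@H](OCc1ccccc1)CC(=O)O | intermediate
11 | 1,3-dioxoisoindolin-2-yl (S)-3-(benzyloxy)octanoate | CCCCC[C@H](OCc1ccccc1)CC(=O)ON1C(=O)c2ccccc2C1=O | intermediate
12 | (2R,8S)-8-(benzyloxy)-1-[3-(benzyloxy)-5-methoxyphenyl]tridecan-2-yl acetate | CCCCC[C@H](OCc1ccccc1)CCCCC[C@H](Cc1cc(OC)cc(OCc2ccccc2)c1)OC(C)=O | intermediate
13 | (2R,8S)-8-hydroxy-1-(3-hydroxy-5-methoxyphenyl)tridecan-2-yl acetate | CCCCC[C@H](O)CCCCC[C@H](Cc1cc(O)cc(OC)c1)OC(C)=O | target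

Total step count: 9. Longest linear sequence: 6 steps (steps 4 to 9, from methyl 3-oxooctanoate); the arene branch (steps 1 to 3) joins at step 8.

Steps most likely to fail:

Step 8. The nickel hydride may isomerise or reduce the terminal olefin of 6 (chain walking), and the C7 radical may be quenched by hydrogen-atom transfer (hydrodecarboxylation) faster than it is captured, so that conversion to 12 would stay low. The fallback replaces the radical coupling by an olefin cross-metathesis and sets out from 9 and 6. Ester 9 would be reduced with i-Bu2AlH (CH2Cl2, −78 °C) to (S)-3-(benzyloxy)octanal F1 and methylenated by a Wittig reaction (Ph3P=CH2, THF, −78 → 0 °C) to (S)-4-(benzyloxy)non-1-ene F2. F2, used in excess, would be cross-metathesised with 6 (second-generation Hoveyda–Grubbs catalyst, CH2Cl2, 40 °C) to the C5=C6 olefin (2R,8S)-8-(benzyloxy)-1-[3-(benzyloxy)-5-methoxyphenyl]tridec-5-en-2-yl acetate F3 (E/Z mixture). Hydrogenation over Pd/C would then saturate the olefin and remove both benzyl groups, so the fallback comes back to the route at the target 13.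

Step 7. The activated ester may lose benzyl alcohol by base-induced β-elimination (to the oct-2-enoate) or hydrolyse during isolation. The fallback changes the radical precursor and sets out from 10. Decarboxylative iodination with a hypervalent iodine reagent (PhI(OAc)2, I2, visible light, CH2Cl2, reflux) would give (S)-2-(benzyloxy)-1-iodoheptane F4, a precursor of the same C7 radical. Nickel hydride catalysed reductive hydroalkylation of 6 with this alkyl iodide (NiBr2·diglyme, 4,4′-di-tert-butyl-2,2′-bipyridine, (EtO)2MeSiH, Na2CO3, DMAc, rt) would come back to the route at 12.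

Step 5. Rearrangement of the imidate to N-benzyltrichloroacetamide, or acid-induced elimination, may outrun O-alkylation of the hindered β-hydroxyl. The fallback forms the C–O bond by reductive etherification and sets out from 8. Silylation (TMSCl, Et3N, CH2Cl2, 0 °C) would give methyl (S)-3-[(trimethylsilyl)oxy]octanoate F5. Treatment with PhCHO, Et3SiH and catalytic TMSOTf (CH2Cl2, −78 °C) would then reduce the intermediate oxocarbenium ion to the benzyl ether, and the fallback comes back to the route at 9.

Further compounds
F1 | step 8 | (S)-3-(benzyloxy)octanal | CCCCC[C@H](OCc1ccccc1)CC=O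
F2 | step 8 | (S)-4-(benzyloxy)non-1-ene | CCCCC[C@H](OCc1ccccc1)CC=C
F3 | step 8 | (2R,8S)-8-(benzyloxy)-1-[3-(benzyloxy)-5-methoxyphenyl]tridec-5-en-2-yl acetate (E/Z mixture) | CCCCC[C@H](OCc1ccccc1)CC=CCC[C@H](Cc1cc(OC)cc(OCc2ccccc2)c1)OC(C)=O
F4 | step 7 | (S)-2-(benzyloxy)-1-iodoheptane | CCCCC[C@H](OCc1ccccc1)CI
F5 | step 5 | methyl (S)-3-[(trimethylsilyl)oxy]octanoate | CCCCC[C@H](O[Si](C)(C)C)CC(=O)OC
A1 | direct plan | (R)-1-[3-(benzyloxy)-5-methoxyphenyl]-6-oxohexan-2-yl acetate | O=CCCC[C@H](Cc1cc(OC)cc(OCc2ccccc2)c1)OC(C)=O
A2 | direct plan | heptan-2-one | CCCCCC(C)=O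
A3 | direct plan | (2R,6E)-1-[3-(benzyloxy)-5-methoxyphenyl]-8-oxotridec-6-en-2-yl acetate | CCCCCC(=O)/C=C/CCC[C@H](Cc1cc(OC)cc(OCc2ccccc2)c1)OC(C)=O
A4 | direct plan | (2R,6E,8S)-1-[3-(benzyloxy)-5-methoxyphenyl]-8-hydroxytridec-6-en-2-yl acetate | CCCCC[C@H](O)/C=C/CCC[C@H](Cc1cc(OC)cc(OCc2ccccc2)c1)OC(C)=O
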